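**Plan**

- Numbering: right half as hydroazulene C1 (carbinol), C2, C3, C3a, C4 (CMe2), C5, C6, C7 (CHOH), C8, C8a, with ring A seven-membered and ring B five-membered; left half as 1-benzoxepine with primes (O1′, C2′ … C9a′), ring C cyclohexane, ring D oxepane.
- Cuts: (a) C5–CH2 of the linker (alkyllithium plus vinylogous ester, Stork–Danheiser); (b) C6 and C7 taken out of ring A, back to a cyclopentanone; (c) C3–C3a and C1–C8a together, a [3+2] annulation of an allenylsilane onto a cyclopentene-1,2-dione; (d) in the left half O1′–C2′ and C5a′–C6′, a polyepoxide cascade from geranylacetone.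
- Forward: ring B is annulated onto a five-membered ring A; the helper C8 carbonyl and the silyl group are removed; ring A grows to seven through a temporary cyclobutanone (dichloroketene [2+2], retro-aldol); rings D and C close in one cascade; the halves are joined at C5.
- Enabling feature: C8a is flanked by C8, a ring CH2 that can be carried as a ketone, so C3a–C8a becomes the β,α pair of an enone whose γ-carbon C4 is quaternary; C3–C2–C1(CH3) of ring B maps onto CH2=C=C(CH3)SiMe3, and the C5/C8 dione offers two-point binding to a chiral Lewis acid.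
- Stereochemistry: C3a from the chiral copper catalyst, C8a from the enforced cis fusion, C1 from convex-face hydration, C7 from CBS reduction; C3′, C5a′ and C9a′ from Shi epoxidation relayed through anti epoxide openings, C6′ equatorial from the chair cascade, C7′ from equatorial Grignard attack.

Key step: step 2

Remark: allene 3 is taken as a catalogue reagent, and the face sense of the copper catalyst cannot be assigned in advance; the (S,S)-ligand is written and its antipode is used if the opposite face is delivered.

**Route**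

Step 1
Reactants: 1 4,4-dimethylcyclopent-2-en-1-one
Product: 2 5,5-dimethylcyclopent-3-ene-1,2-dione (future C8 carbonyl conjugated; future C5 carbonyl next to CMe2)
Conditions: SeO2 (1.2 equiv), 1,4-dioxane–H2O, 90 °C
Reagents that add atoms: selenium dioxide, O=[Se]=O
Why: Riley oxidation of the only enolisable α-methylene (between the carbonyl and the quaternary carbon) should give the 1,2-dione; the γ-position is quaternary, so allylic oxidation cannot compete.

Step 2
Reactants: 2 5,5-dimethylcyclopent-3-ene-1,2-dione; 3 trimethyl(1-methylpropa-1,2-dien-1-yl)silane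
Product: 5 cis-fused ketol (cis-bicyclo[3.3.0]oct-1-ene in target numbering: 1-methyl; 2-trimethylsilyl; 4,4-dimethyl; 5-ketone; 8-hydroxyl on the ring B side; C3a/C8a as in the target), via annulated 1,2-diketone 4 (not isolated)
Conditions: Cu(SbF6)2 with (S,S)-t-Bu-box [2,2′-(propane-2,2-diyl)bis((4S)-4-tert-butyl-4,5-dihydrooxazole)] (10 mol %), 4 Å sieves, CH2Cl2, −78 °C; then LiBH(s-Bu)3 (1.05 equiv), THF, −78 °C; H2O
Reagents that add atoms: none
Why: Proposed new method: the dione binds the C2-symmetric dicationic divalent copper centre through both carbonyl oxygens, the CH2 terminus of 3 adds to the enone β-carbon C3a from the open face, the β-silyl vinyl cation undergoes a 1,2-silyl shift and is captured by the copper enolate through C8a, and the cold hydride quench then reduces the less hindered C8 carbonyl of 4 before it can enolise toward C8a. The closest known reactions are the TiCl4-promoted Danheiser annulation of allenylsilanes with cyclic enones and copper bis(oxazoline) catalysis of additions to chelating 1,2-dicarbonyl acceptors. Ring B closes by attack of the enolate carbon on the linear vinyl cation (5-endo with respect to the cation, enolexo with respect to the enolate), so C3–C3a and C1–C8a arise in one cationic cascade. C3a is set by the ligand-controlled face of the first addition, C8a follows because the tethered cation can reach the enolate only from the same face (cis-bicyclo[3.3.0]octane), and the C8 carbinol is a helper centre removed in step 3. The step needs 1,4- over 1,2-addition and annulation over desilylative propargylation: the quaternary C4 shields the C5 carbonyl and forbids dienolisation, double activation raises the electrophilicity of C3a, and the non-nucleophilic SbF6 counter-ion leaves silicon on carbon for the shift.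

Step 3
Reactants: 5 cis-fused ketol
Product: 6 cis-fused C5 ketone carrying the C1=C2 vinylsilane (C8 now CH2)
Conditions: SmI2 (2.5 equiv), THF–MeOH, −78 → 23 °C
Reagents that add atoms: none
Why: SmI2 reduction of an α-hydroxy ketone (ketyl at C5, second electron transfer, loss of the C8 oxygen, protonation of the samarium enolate) should remove the helper oxygen and leave the C5 ketone.

Step 4
Reactants: 6 cis-fused C5 ketone carrying the vinylsilane
Product: 7 cis-fused C5 ketone with the C1=C2 trisubstituted alkene (1,4,4-trimethyl)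
Conditions: TsOH·H2O (0.2 equiv), wet MeCN, 45 °C
Reagents that add atoms: none
Why: Protodesilylation of a vinylsilane: ipso protonation at C2 gives a tertiary β-silyl cation at C1 that loses silicon, so the alkene stays in place.

Step 5
Reactants: 7 cis-fused alkene ketone
Product: 8 cis-fused hydroxy ketone (C1 tertiary alcohol with OH cis to H-8a; C5 ketone)
Conditions: Co(acac)2 (20 mol %), PhSiH3, O2 (1 atm), THF, 23 °C; then PPh3
Reagents that add atoms: dioxygen, O=O
Why: Mukaiyama hydration by hydrogen-atom transfer: H adds to C2 and the tertiary C1 radical should be trapped by O2 on the convex face of the cis-fused bicycle (anti to ring A), which sets C1.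

Step 6
Reactants: 8 cis-fused hydroxy ketone
Product: 9 C5 trimethylsilyl enol ether (C5=C8) with the C1 alcohol as its trimethylsilyl ether
Conditions: TMSOTf (2.5 equiv), Et3N, CH2Cl2, 0 °C
Reagents that add atoms: trimethylsilyl trifluoromethanesulfonate, C[Si](C)(C)OS(=O)(=O)C(F)(F)F
Why: Soft enolisation and silylation: the C5 ketone can enolise only toward C8 because C4 is quaternary, so a single silyl enol ether forms while the tertiary alcohol is capped.

Step 7
Reactants: 9 C5 trimethylsilyl enol ether
Product: 10 tricyclic dichlorocyclobutanone (new C7 carbonyl bonded to C8; new C6 as CCl2 bonded to C5; cyclobutane cis-fused on the convex face of ring A)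
Conditions: Cl2CHCOCl (1.3 equiv), Et3N (1.4 equiv), hexane, 23 °C, slow addition
Reagents that add atoms: dichloroacetyl chloride, O=C(Cl)C(Cl)Cl
Why: Ketene–silyl enol ether [2+2] cycloaddition: the electrophilic ketene carbonyl carbon bonds to the nucleophilic C8 and CCl2 to C5, building the temporary four-membered ring that holds the future C6 and C7.

Step 8
Reactants: 10 tricyclic dichlorocyclobutanone
Product: 12 cis-fused hydroazulene-5,7-dione (1-hydroxy-1,4,4-trimethyl; ring A now seven-membered), via dechlorinated cyclobutanone 11 (not isolated)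
Conditions: Zn dust, AcOH, 23 °C; then i-PrOH–H2O, 80 °C
Reagents that add atoms: none
Why: Zinc removes both chlorines, then desilylation triggers retro-aldol cleavage of the strained C5–C8 bond (fragmentation of the bicyclo[3.2.0]heptanone), which should expand ring A from five to seven members.

Step 9
Reactants: 12 cis-fused hydroazulene-5,7-dione
Product: 13 6-methyl-5,7-dione (1-hydroxy-1,4,4,6-tetramethyl; C6 epimers and enol forms)
Conditions: MeI (1.5 equiv), K2CO3, acetone, 56 °C
Reagents that add atoms: iodomethane, CI
Why: C-alkylation of the 1,3-dione enolate at the doubly activated C6 installs the C6 methyl; the C6 centre is epimerisable and becomes planar later.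

Step 10
Reactants: 13 6-methyl-5,7-dione
Product: 14 vinylogous ester (7-isobutoxy; C6=C7; C5 ketone; free C1 alcohol)
Conditions: i-BuOH, PPTS (0.1 equiv), toluene, 110 °C, Dean–Stark
Reagents that add atoms: 2-methylpropan-1-ol, CC(C)CO
Why: Acid-catalysed enol ether formation should occur at the less hindered C7 carbonyl, because C5 is flanked by the quaternary C4.

Step 11
Reactants: 14 vinylogous ester
Product: 15 vinylogous ester with the C1 alcohol as its triethylsilyl ether
Conditions: TESOTf (1.5 equiv), 2,6-lutidine, CH2Cl2, −78 → 0 °C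
Reagents that add atoms: triethylsilyl trifluoromethanesulfonate, CC[Si](CC)(CC)OS(=O)(=O)C(F)(F)F
Why: Silyl triflate silylation of the tertiary alcohol removes the only acidic proton before the organolithium addition.

Step 12
Reactants: 16 (E)-geranylacetone [(5E)-6,10-dimethylundeca-5,9-dien-2-one]; 17 benzyloxyacetaldehyde
Product: 18 β-hydroxy ketone (aldol adduct at the methyl carbon; carbinol epimers)
Conditions: LiN(i-Pr)2 (1.05 equiv), THF, −78 °C; then 17; H2O
Reagents that add atoms: none
Why: Kinetic aldol: the amide base deprotonates the methyl side of the methyl ketone and the enolate adds to the aldehyde; the new carbinol centre is lost in step 13.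

Step 13
Reactants: 18 β-hydroxy ketone
Product: 20 (E)-enone (benzyloxymethyl-substituted enone with both trisubstituted alkenes intact), via mesylate 19 (not isolated)
Conditions: MsCl (1.5 equiv), Et3N (4 equiv), CH2Cl2, 0 → 23 °C
Reagents that add atoms: none
Why: Mesylation followed by E1cB elimination should give the conjugated (E)-enone.

Step 14
Reactants: 20 (E)-enone
Product: 21 bis-epoxy enone (both trisubstituted alkenes epoxidised; all three stereogenic epoxide carbons R)
Conditions: D-fructose-derived Shi ketone (0.4 equiv), KHSO5 (as Oxone, 2KHSO5·KHSO4·K2SO4), K2CO3, Bu4NHSO4 (cat.), MeCN–dimethoxymethane–aq. Na2B4O7 buffer, 0 °C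
Reagents that add atoms: potassium peroxymonosulfate, [K+].[O-]OS(=O)(=O)O
Why: Shi epoxidation: the chiral dioxirane epoxidises the two electron-rich trisubstituted alkenes (not the enone) through the spiro transition state, giving the (R)-configured carbons that become C3′, C9a′ and C5a′.

Step 15
Reactants: 21 bis-epoxy enone
Product: 22 (Z)-triethylsilyl enol ether whose nucleophilic carbon carries the CH2CH2OBn linker
Conditions: Et3SiH (1.2 equiv), RhCl(PPh3)3 (1 mol %), THF, 50 °C
Reagents that add atoms: triethylsilane, CC[SiH](CC)CC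
Why: Rhodium-catalysed 1,4-hydrosilylation of the enone with a monohydrosilane should give the regiodefined silyl enol ether without touching the epoxides.

Step 16
Reactants: 22 (Z)-triethylsilyl enol ether
Product: 23 trans-fused bicyclic ketone (rings C and D closed; C7′ ketone; C3′ triethylsilyl ether; C6′ equatorial CH2CH2OBn)
Conditions: TESOTf (0.2 equiv), 2,6-di-tert-butyl-4-methylpyridine (0.5 equiv), CH2Cl2, −78 °C; Et3N
Reagents that add atoms: none
Why: Tandem endo-selective oxa- and carbacyclisation of a polyepoxide: the silylated terminal epoxide is opened at its tertiary carbon by the oxygen of the internal epoxide (ring D), the epoxonium ion is opened with inversion at C5a′ by the enol silane through a chair (ring C), and the released silyl cation carries the chain; C6′ is equatorial kinetically or by equilibration next to the ketone.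

Step 17
Reactants: 23 trans-fused bicyclic ketone
Product: 24 tertiary alcohol (C7′ axial OH, equatorial methyl)
Conditions: MeMgBr (3 equiv), CeCl3 (3 equiv), THF, −78 → 0 °C; H2O
Reagents that add atoms: methylmagnesium bromide, C[Mg]Br
Why: Organocerium-type Grignard addition: equatorial attack, away from the axial C5a′ methyl, should give the axial tertiary alcohol without enolisation.

Step 18
Reactants: 24 tertiary alcohol
Product: 25 bis(triethylsilyl) ether with the benzyl ether intact
Conditions: TESOTf (2 equiv), 2,6-lutidine, CH2Cl2, 0 → 23 °C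
Reagents that add atoms: triethylsilyl trifluoromethanesulfonate, CC[Si](CC)(CC)OS(=O)(=O)C(F)(F)F
Why: Silyl triflate silylation caps the hindered tertiary alcohol so that no acidic proton remains for the lithiation.

Step 19
Reactants: 25 bis(triethylsilyl) ether
Product: 26 primary alcohol (2-hydroxyethyl at C6′)
Conditions: H2 (1 atm), Pd/C, EtOAc, 23 °C
Reagents that add atoms: none
Why: Hydrogenolysis of the benzyl ether under neutral conditions leaves the silyl ethers in place.

Step 20
Reactants: 26 primary alcohol
Product: 27 primary iodide (2-iodoethyl at C6′)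
Conditions: I2, PPh3, imidazole, CH2Cl2, 0 → 23 °C
Reagents that add atoms: iodine, II
Why: Appel-type iodination of the primary alcohol through the alkoxyphosphonium salt and SN2 displacement.

Step 21
Reactants: 27 primary iodide; 15 silylated vinylogous ester
Product: 30 enone (C7 ketone; C5=C6 tetrasubstituted alkene carrying the linker and the left half; three triethylsilyl ethers), via alkyllithium 28 (not isolated), via lithium alkoxide adduct 29 (not isolated)
Conditions: t-BuLi (2.1 equiv), Et2O–pentane, −78 °C; then 15, THF, −78 → 0 °C; then 1 M aq. HCl, THF, 0 °C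
Reagents that add atoms: none
Why: Stork–Danheiser sequence: iodine–lithium exchange, 1,2-addition of the primary alkyllithium to the C5 carbonyl, then acid hydrolysis of the enol ether with dehydration, which transposes the carbonyl to C7 and creates the C5=C6 alkene.

Step 22
Reactants: 30 enone
Product: 31 (7S)-allylic alcohol with three triethylsilyl ethers
Conditions: (R)-2-methyl-CBS-oxazaborolidine (0.5 equiv), BH3·SMe2 (1.5 equiv), THF, −30 °C; MeOH
Reagents that add atoms: none
Why: Corey–Bakshi–Shibata reduction: with the methyl-substituted alkenyl carbon C6 as the large group, the (R)-catalyst should deliver hydride to the face that gives the (7S)-alcohol (OH cis to ring B), in line with the convex-face preference of the bicycle.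

Step 23
Reactants: 31 (7S)-allylic alcohol
Product: 32 CNP0276044.1
Conditions: Bu4NF (6 equiv), THF, 23 → 45 °C
Reagents that add atoms: none
Why: Fluoride cleaves the one secondary and two tertiary triethylsilyl ethers under basic conditions that spare the allylic alcohol.

**Compound list**

1 | 4,4-dimethylcyclopent-2-en-1-one | O=C1C=CC(C)(C)C1 | starting material
2 | 5,5-dimethylcyclopent-3-ene-1,2-dione | O=C1C=CC(C)(C)C1=O | intermediate
3 | trimethyl(1-methylpropa-1,2-dien-1-yl)silane | C=C=C(C)[Si](C)(C)C | starting material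
4 | annulated cis-fused 1,2-diketone (C5 and C8 ketones; C1=C2 vinylsilane) | CC1(C)[C@@H]2CC([Si](C)(C)C)=C(C)[C@@H]2C(=O)C1=O | intermediate
5 | cis-fused ketol (C8 hydroxyl; C5 ketone; vinylsilane) | CC1(C)[C@@H]2CC([Si](C)(C)C)=C(C)[C@@H]2[C@H](O)C1=O | intermediate
6 | cis-fused C5 ketone with C1=C2 vinylsilane | CC1(C)[C@@H]2CC([Si](C)(C)C)=C(C)[C@@H]2CC1=O | intermediate
7 | cis-fused C5 ketone with C1=C2 alkene | CC1(C)[C@@H]2CC=C(C)[C@@H]2CC1=O | intermediate
8 | cis-fused hydroxy ketone (C1 tertiary alcohol; C5 ketone) | CC1(C)[C@@H]2CC[C@@](C)(O)[C@@H]2CC1=O | intermediate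
9 | C5 trimethylsilyl enol ether with C1 trimethylsilyl ether | CC1(C)[C@@H]2CC[C@@](C)(O[Si](C)(C)C)[C@@H]2C=C1O[Si](C)(C)C | intermediate
10 | tricyclic dichlorocyclobutanone | CC1(C)[C@@H]2CC[C@@](C)(O[Si](C)(C)C)[C@@H]2[C@H]3C(=O)C(Cl)(Cl)[C@@]13O[Si](C)(C)C | intermediate
11 | dechlorinated tricyclic cyclobutanone | CC1(C)[C@@H]2CC[C@@](C)(O[Si](C)(C)C)[C@@H]2[C@H]3C(=O)C[C@@]13O[Si](C)(C)C | intermediate
12 | cis-fused 1-hydroxy-1,4,4-trimethylhydroazulene-5,7-dione | CC1(C)[C@@H]2CC[C@@](C)(O)[C@@H]2CC(=O)CC1=O | intermediate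
13 | cis-fused 1-hydroxy-1,4,4,6-tetramethylhydroazulene-5,7-dione (C6 epimers) | CC1(C)[C@@H]2CC[C@@](C)(O)[C@@H]2CC(=O)C(C)C1=O | intermediate
14 | vinylogous ester (7-isobutoxy; C5 ketone; C1 alcohol) | CC1(C)[C@@H]2CC[C@@](C)(O)[C@@H]2CC(OCC(C)C)=C(C)C1=O | intermediate
15 | vinylogous ester with C1 triethylsilyl ether | CC1(C)[C@@H]2CC[C@@](C)(O[Si](CC)(CC)CC)[C@@H]2CC(OCC(C)C)=C(C)C1=O | intermediate
16 | (E)-geranylacetone | CC(=O)CC/C=C(\C)CCC=C(C)C | starting material
17 | benzyloxyacetaldehyde | O=CCOCc1ccccc1 | starting material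
18 | β-hydroxy ketone (aldol adduct) | OC(COCc1ccccc1)CC(=O)CC/C=C(\C)CCC=C(C)C | intermediate
19 | mesylate of 18 | CS(=O)(=O)OC(COCc1ccccc1)CC(=O)CC/C=C(\C)CCC=C(C)C | intermediate
20 | (E)-enone | O=C(/C=C/COCc1ccccc1)CC/C=C(\C)CCC=C(C)C | intermediate
21 | bis-epoxy enone | O=C(/C=C/COCc1ccccc1)CC[C@H]1O[C@]1(C)CC[C@H]1OC1(C)C | intermediate
22 | (Z)-triethylsilyl enol ether of the bis-epoxide | CC[Si](CC)(CC)O/C(CC[C@H]1O[C@]1(C)CC[C@H]1OC1(C)C)=C\CCOCc1ccccc1 | intermediate
23 | trans-fused oxepane–cyclohexanone (C3′ triethylsilyl ether; C6′ CH2CH2OBn) | c1ccccc1COCC[C@@H]2[C@@]3(C)CC[C@@H](O[Si](CC)(CC)CC)C(C)(C)O[C@@H]3CCC2=O | intermediate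
24 | C7′ tertiary alcohol | c1ccccc1COCC[C@@H]2[C@@]3(C)CC[C@@H](O[Si](CC)(CC)CC)C(C)(C)O[C@@H]3CC[C@]2(C)O | intermediate
25 | bis(triethylsilyl) ether benzyl ether | c1ccccc1COCC[C@@H]2[C@@]3(C)CC[C@@H](O[Si](CC)(CC)CC)C(C)(C)O[C@@H]3CC[C@]2(C)O[Si](CC)(CC)CC | intermediate
26 | left-half primary alcohol | OCC[C@@H]1[C@@]2(C)CC[C@@H](O[Si](CC)(CC)CC)C(C)(C)O[C@@H]2CC[C@]1(C)O[Si](CC)(CC)CC | intermediate
27 | left-half primary iodide | ICC[C@@H]1[C@@]2(C)CC[C@@H](O[Si](CC)(CC)CC)C(C)(C)O[C@@H]2CC[C@]1(C)O[Si](CC)(CC)CC | intermediate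
28 | left-half alkyllithium | [Li]CC[C@@H]1[C@@]2(C)CC[C@@H](O[Si](CC)(CC)CC)C(C)(C)O[C@@H]2CC[C@]1(C)O[Si](CC)(CC)CC | intermediate
29 | lithium alkoxide adduct at C5 (C5 epimers) | CC1(C)[C@@H]2CC[C@@](C)(O[Si](CC)(CC)CC)[C@@H]2CC(OCC(C)C)=C(C)C1(O[Li])CC[C@@H]3[C@@]4(C)CC[C@@H](O[Si](CC)(CC)CC)C(C)(C)O[C@@H]4CC[C@]3(C)O[Si](CC)(CC)CC | intermediate
30 | coupled enone (C7 ketone; C5=C6; three triethylsilyl ethers) | CC1=C(CC[C@@H]2[C@@]3(C)CC[C@@H](O[Si](CC)(CC)CC)C(C)(C)O[C@@H]3CC[C@]2(C)O[Si](CC)(CC)CC)C(C)(C)[C@@H]2CC[C@@](C)(O[Si](CC)(CC)CC)[C@@H]2CC1=O | intermediate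
31 | (7S)-allylic alcohol tris(triethylsilyl) ether | CC1=C(CC[C@@H]2[C@@]3(C)CC[C@@H](O[Si](CC)(CC)CC)C(C)(C)O[C@@H]3CC[C@]2(C)O[Si](CC)(CC)CC)C(C)(C)[C@@H]2CC[C@@](C)(O[Si](CC)(CC)CC)[C@@H]2C[C@@H]1O | intermediate
32 | CNP0276044.1: (1R,3aR,7S,8aR)-5-{2-[(3R,5aR,6R,7S,9aR)-3,7-dihydroxy-2,2,5a,7-tetramethyldecahydro-1-benzoxepin-6-yl]ethyl}-1,4,4,6-tetramethyl-1,2,3,3a,4,7,8,8a-octahydroazulene-1,7-diol | CC1=C(CC[C@@H]2[C@@]3(C)CC[C@@H](O)C(C)(C)O[C@@H]3CC[C@]2(C)O)C(C)(C)[C@@H]2CC[C@@](C)(O)[C@@H]2C[C@@H]1O | target

**Count and risks**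

Total steps: 23. Longest linear sequence: 14 (steps 1–11 and 21–23); the left-half branch is steps 12–20.

Step 2 (proposed method). The catalyst may discriminate the enone faces poorly, and desilylative propargylation or 1,2-addition may outrun the silyl shift and ring closure. The fallback is a racemic annulation with enzymatic resolution. Starting from 2 and 3, TiCl4 (1.1 equiv, CH2Cl2, −78 °C) promotes the Danheiser annulation, and the cold mixture is reduced with NaBH4 in MeOH to the racemic ketol, that is 5 together with its enantiomer ent-5 F2. Lipase-catalysed acylation (Candida antarctica lipase B or Burkholderia cepacia lipase, vinyl acetate, MTBE) of the faster enantiomer should give the acetate of 5 F1, which is separated from F2; if the enzyme prefers the other enantiomer, unreacted 5 goes into step 3 as it is. SmI2 (THF–MeOH, −78 °C) cleaves the α-acetoxy group of F1 and the route is rejoined at 6.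

Step 21. The alkyllithium may enolise 15 or fail to add to the C5 carbonyl, which sits between the quaternary C4 and the methyl-bearing C6. The fallback joins the halves by B-alkyl Suzuki–Miyaura coupling. From 13, NaBH4 (MeOH, −78 °C) should reduce the less hindered C7 ketone from the convex face to the hydroxy ketone F5; TESOTf and 2,6-lutidine give the bis(triethylsilyl) ether F6; KN(SiMe3)2 and PhNTf2 give the C5 enol triflate F7, since enolisation is possible only toward C6. Separately, iodide 27 is dehydroiodinated (KOt-Bu, THF) to the vinyl compound F8, which 9-BBN-H converts into the alkylborane F9. Pd(dppf)Cl2, AsPh3 and Cs2CO3 in DMF–H2O couple F9 with F7 to the tetrakis(triethylsilyl) ether F10, and Bu4NF rejoins the route at 32.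

Step 5. The planar C1 radical may be trapped by oxygen on both faces, giving poor facial selectivity at the tertiary carbinol. The fallback goes through an epoxide. From 7, m-CPBA (NaHCO3, CH2Cl2, 0 °C) should epoxidise the trisubstituted alkene on the convex face to the epoxy ketone F3; LiAlH4 (THF, 0 °C) opens the epoxide at the secondary C2 and reduces the ketone to the diol F4; Dess–Martin periodinane oxidises only the secondary C5 alcohol and the route is rejoined at 8.

Further compounds
F1 | step 2 | acetate of ketol 5 | CC1(C)[C@@H]2CC([Si](C)(C)C)=C(C)[C@@H]2[C@H](OC(C)=O)C1=O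
F2 | step 2 | ent-5 (enantiomer of ketol 5) | CC1(C)[C@H]2CC([Si](C)(C)C)=C(C)[C@H]2[C@@H](O)C1=O
F3 | step 5 | convex-face C1–C2 epoxy ketone | CC1(C)[C@@H]2C[C@H]3O[C@@]3(C)[C@@H]2CC1=O
F4 | step 5 | C1,C5-diol (C5 carbinol epimers) | CC1(C)[C@@H]2CC[C@@](C)(O)[C@@H]2CC1O
F5 | step 21 | 1,7-dihydroxy-1,4,4,6-tetramethylhydroazulen-5-one (C6 epimers) | CC1(C)[C@@H]2CC[C@@](C)(O)[C@@H]2C[C@H](O)C(C)C1=O
F6 | step 21 | bis(triethylsilyl) ether of F5 | CC1(C)[C@@H]2CC[C@@](C)(O[Si](CC)(CC)CC)[C@@H]2C[C@H](O[Si](CC)(CC)CC)C(C)C1=O
F7 | step 21 | C5 enol triflate (C5=C6) | CC1=C(OS(=O)(=O)C(F)(F)F)C(C)(C)[C@@H]2CC[C@@](C)(O[Si](CC)(CC)CC)[C@@H]2C[C@@H]1O[Si](CC)(CC)CC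
F8 | step 21 | left-half vinyl compound | C=C[C@@H]1[C@@]2(C)CC[C@@H](O[Si](CC)(CC)CC)C(C)(C)O[C@@H]2CC[C@]1(C)O[Si](CC)(CC)CC
F9 | step 21 | left-half B-alkyl-9-borabicyclo[3.3.1]nonane | C1CCC2CCCC1B2CC[C@@H]1[C@@]2(C)CC[C@@H](O[Si](CC)(CC)CC)C(C)(C)O[C@@H]2CC[C@]1(C)O[Si](CC)(CC)CC
F10 | step 21 | tetrakis(triethylsilyl) ether of the target | CC1=C(CC[C@@H]2[C@@]3(C)CC[C@@H](O[Si](CC)(CC)CC)C(C)(C)O[C@@H]3CC[C@]2(C)O[Si](CC)(CC)CC)C(C)(C)[C@@H]2CC[C@@](C)(O[Si](CC)(CC)CC)[C@@H]2C[C@@H]1O[Si](CC)(CC)CC
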